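Feature: DMGF is the 6,8''-linked dimer of genkwanin (plain locants for the 6-linked flavone, double-primed for the 8''-linked one). Its ring A hydroxyls on C5 and C5'' each sit peri to a ring C carbonyl (C4=O, C4''=O), and O-C5 is one of four groups ortho to the C6-C8'' axis (with C7-OMe, C7''-OMe and O1'' on C8a'').
Last disconnection: the C5-O and C5''-O bonds are made from C-H bonds, steered by those two carbonyls, on the 5,5''-dideoxy biflavone diacetate 11. Only acetate removal follows.
11 goes back to biaryl diketone 7 by twofold flavone construction (double Claisen-Schmidt condensation with 4-hydroxybenzaldehyde, double I2/DMSO closure). Both rings C form together in step 7, and rings A and B are bought.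
7 is cut at the axis (Suzuki-Miyaura, only three ortho groups at that stage) into the C5 boronate and the C3 iodide of paeonol.
The C3 iodide is made from resacetophenone (iodination between the two hydroxyls, then 4-O-methylation), because halogenation of paeonol itself goes to C5. The 5-OH/7-OMe pattern therefore needs no selective demethylation.

Key step: step 9

Assumption: the target SMILES carries no descriptor for the C6-C8'' axis and the molecule has no stereocentre, so the axis is made as the racemate.

Step 1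
Reactants: 1 paeonol (1-(2-hydroxy-4-methoxyphenyl)ethan-1-one)
Product: 2 C5-bromopaeonol (1-(5-bromo-2-hydroxy-4-methoxyphenyl)ethan-1-one)
Conditions: NBS (1.05 equiv), MeCN, 0 °C to rt, dark
Reagents that add atoms: N-bromosuccinimide, O=C1CCC(=O)N1Br
Why: Electrophilic aromatic bromination goes para to the phenol and ortho to the methoxy group (C5), because C3 is squeezed between two oxygen substituents and the polar, radical-free medium leaves the acetyl methyl alone.

Step 2
Reactants: 2 C5-bromopaeonol
Product: 3 C5-borylated paeonol (1-[2-hydroxy-4-methoxy-5-(4,4,5,5-tetramethyl-1,3,2-dioxaborolan-2-yl)phenyl]ethan-1-one)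
Conditions: B2pin2 (1.2 equiv), PdCl2(dppf) (3 mol %), KOAc (3 equiv), 1,4-dioxane, 90 °C
Reagents that add atoms: bis(pinacolato)diboron, CC1(C)OB(B2OC(C)(C)C(C)(C)O2)OC1(C)C
Why: Miyaura borylation tolerates the ketone and the hydrogen-bonded phenol under the weak base KOAc, and boron is put on the less hindered half, whose boronate with one ortho substituent resists protodeboronation better than a 2,6-dioxygenated one would.

Step 3
Reactants: 4 resacetophenone (1-(2,4-dihydroxyphenyl)ethan-1-one)
Product: 5 C3-iodoresacetophenone (1-(2,4-dihydroxy-3-iodophenyl)ethan-1-one)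
Conditions: I2 (0.4 equiv), HIO3 (0.2 equiv), EtOH/H2O, rt
Reagents that add atoms: iodine, II; iodic acid, O=I(=O)O
Why: Oxidative electrophilic iodination of chelated resacetophenone is known to take place at C3, the carbon ortho to both hydroxyls, which gives the regiochemistry that direct halogenation of paeonol (C5-selective, see step 1) cannot give.

Step 4
Reactants: 5 C3-iodoresacetophenone
Product: 6 C3-iodopaeonol (1-(2-hydroxy-3-iodo-4-methoxyphenyl)ethan-1-one)
Conditions: MeI (1.05 equiv), K2CO3 (1.1 equiv), acetone, 50 °C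
Reagents that add atoms: iodomethane, CI
Why: Williamson etherification with one equivalent of MeI hits only the free and more acidic 4-OH, since the 2-OH is held in a hydrogen bond to the acetyl oxygen, the same selectivity that turns resacetophenone into paeonol.

Step 5
Reactants: 3 C5-borylated paeonol; 6 C3-iodopaeonol
Product: 7 biaryl diketone (3,5'-diacetyl-2,4'-dihydroxy-2',6-dimethoxy-1,1'-biphenyl)
Conditions: Pd(OAc)2 (5 mol %), SPhos (10 mol %), K3PO4 (4 equiv), 1,4-dioxane/H2O, 90 °C
Reagents that add atoms: none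
Why: Suzuki-Miyaura coupling with the bulky, electron-rich SPhos ligand is established for biaryls with three ortho substituents, the reactive C-I bond offsets the phenoxide donor beside it in the oxidative addition to zerovalent palladium, and the extra base covers both acidic phenols.

Step 6
Reactants: 7 biaryl diketone; 8 4-hydroxybenzaldehyde (2.5 equiv)
Product: 9 bis-chalcone ((2E,2'E)-1,1'-(2,4'-dihydroxy-2',6-dimethoxy[1,1'-biphenyl]-3,5'-diyl)bis[3-(4-hydroxyphenyl)prop-2-en-1-one])
Conditions: KOH (50% aq., excess), EtOH, rt to 40 °C; then cold dilute HCl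
Reagents that add atoms: none
Why: In this twofold Claisen-Schmidt condensation both acetyl groups lie meta to the axis and are unhindered, excess KOH makes up for the lower electrophilicity of the phenoxide form of 8, and E1cB dehydration gives the E-enones.

Step 7
Reactants: 9 bis-chalcone
Product: 10 dideoxy biflavone diol (4',4'''-dihydroxy-7,7''-dimethoxy-6,8''-biflavone)
Conditions: I2 (20 mol %), DMSO, 130 °C
Reagents that add atoms: none
Why: The I2/DMSO oxidative cyclisation is the standard way from 2'-hydroxychalcones to flavones, tolerates free ring B phenols and aryl methyl ethers, and closes each ring C through the only ortho phenol available, so the 6- and 8''-linkages are fixed by the substitution pattern of 7.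

Step 8
Reactants: 10 dideoxy biflavone diol
Product: 11 dideoxy biflavone diacetate (4',4'''-diacetoxy-7,7''-dimethoxy-6,8''-biflavone)
Conditions: Ac2O (4 equiv), pyridine, DMAP (cat.), rt
Reagents that add atoms: acetic anhydride, CC(=O)OC(C)=O
Why: Pyridine/DMAP-catalysed O-acylation turns both ring B phenols into acetates, which lowers the electron density of ring B and removes the free phenols that a trivalent iodine oxidant would dearomatise.

Step 9
Reactants: 11 dideoxy biflavone diacetate
Product: 13 DMGF 4',4'''-diacetate, via bis(trifluoroacetate) 12 (not isolated)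
Conditions: [RuCl2(p-cymene)]2 (10 mol %), PhI(OCOCF3)2 (2 x 2 equiv, in portions), TFA/TFAA 3:1, 80 °C; evaporate, then THF/H2O, rt
Reagents that add atoms: [bis(trifluoroacetoxy)iodo]benzene, O=C(OI(OC(=O)C(F)(F)F)c1ccccc1)C(F)(F)F
Why: In TFA the chloride ligands are exchanged for trifluoroacetate, the resulting divalent ruthenium carboxylate binds a pyranone carbonyl oxygen and cleaves the peri C-H bond by carboxylate-assisted metalation to a five-membered ruthenacycle (Ru, O, C4, C4a, C5), and oxidation by PhI(OCOCF3)2 to tetravalent ruthenium followed by C-O reductive elimination leaves an aryl trifluoroacetate; the same cycle runs at C5'' and at C5. TFAA keeps both new oxygens masked as in 12, so that no free phenol is exposed to the trivalent iodine oxidant and no chelating product ties up the catalyst, and brief hydrolysis then frees the two chelated phenols while the much less electrophilic acetates stay. The closest known reaction type is the ruthenium-catalysed ketone-directed ortho C-H hydroxylation of aryl ketones, which is established at C5 of chromones and flavones with this catalyst, oxidant and solvent pair, so that only its twofold use in one molecule goes beyond the known examples. No ring is closed and no stereocentre is set; the incoming C5 oxygen becomes the fourth ortho substituent of the C6-C8'' axis, which is obtained as the racemate. The step needs site selectivity among all aryl and vinyl C-H bonds: only C5-H and C5''-H allow a five-membered chelate (C3-H would need a four-membered one, and C8-H, C6''-H and ring B are out of reach of the carbonyls), protonation of the pyranones in TFA damps undirected oxidation of the methoxy-bearing rings A, and the acetates both deactivate ring B and are far weaker donors than the carbonyls. C5''-H has only a hydrogen neighbour and should react first, whereas C5-H lies next to the twisted 8''-aryl group, which shows just its ipso carbon in the plane of ring A, so that metalation should still be possible but slower, and this is met by the higher catalyst loading and the portionwise oxidant.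

Step 10
Reactants: 13 DMGF 4',4'''-diacetate
Product: 14 DMGF (5,5'',4',4'''-tetrahydroxy-7,7''-dimethoxy-6,8''-biflavone, racemic axis)
Conditions: K2CO3 (3 equiv), MeOH/THF, rt; then dilute HCl
Reagents that add atoms: none
Why: Base-catalysed transesterification cleaves aryl acetates at room temperature without touching the aryl methyl ethers, the pyranone rings or the chelated 5-hydroxyls, and material that lost an acetate by acyl exchange in step 9 converges on the same product.

Compound list
1 | paeonol, 1-(2-hydroxy-4-methoxyphenyl)ethan-1-one | CC(=O)c1ccc(OC)cc1O | starting material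
2 | C5-bromopaeonol, 1-(5-bromo-2-hydroxy-4-methoxyphenyl)ethan-1-one | CC(=O)c1cc(Br)c(OC)cc1O | intermediate
3 | C5-borylated paeonol, 1-[2-hydroxy-4-methoxy-5-(4,4,5,5-tetramethyl-1,3,2-dioxaborolan-2-yl)phenyl]ethan-1-one | CC(=O)c1cc(B2OC(C)(C)C(C)(C)O2)c(OC)cc1O | intermediate
4 | resacetophenone, 1-(2,4-dihydroxyphenyl)ethan-1-one | CC(=O)c1ccc(O)cc1O | starting material
5 | C3-iodoresacetophenone, 1-(2,4-dihydroxy-3-iodophenyl)ethan-1-one | CC(=O)c1ccc(O)c(I)c1O | intermediate
6 | C3-iodopaeonol, 1-(2-hydroxy-3-iodo-4-methoxyphenyl)ethan-1-one | CC(=O)c1ccc(OC)c(I)c1O | intermediate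
7 | biaryl diketone, 3,5'-diacetyl-2,4'-dihydroxy-2',6-dimethoxy-1,1'-biphenyl | CC(=O)c1cc(-c2c(OC)ccc(C(C)=O)c2O)c(OC)cc1O | intermediate
8 | 4-hydroxybenzaldehyde | O=Cc1ccc(O)cc1 | starting material
9 | bis-chalcone, (2E,2'E)-1,1'-(2,4'-dihydroxy-2',6-dimethoxy[1,1'-biphenyl]-3,5'-diyl)bis[3-(4-hydroxyphenyl)prop-2-en-1-one] | O=C(/C=C/c1ccc(O)cc1)c1cc(-c2c(OC)ccc(C(=O)/C=C/c3ccc(O)cc3)c2O)c(OC)cc1O | intermediate
10 | 4',4'''-dihydroxy-7,7''-dimethoxy-6,8''-biflavone | COc1cc2oc(-c3ccc(O)cc3)cc(=O)c2cc1-c1c(OC)ccc2c(=O)cc(-c3ccc(O)cc3)oc12 | intermediate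
11 | 4',4'''-diacetoxy-7,7''-dimethoxy-6,8''-biflavone (precursor of the key step) | COc1cc2oc(-c3ccc(OC(C)=O)cc3)cc(=O)c2cc1-c1c(OC)ccc2c(=O)cc(-c3ccc(OC(C)=O)cc3)oc12 | intermediate
12 | 4',4'''-diacetoxy-7,7''-dimethoxy-5,5''-bis(trifluoroacetoxy)-6,8''-biflavone (not isolated) | COc1cc2oc(-c3ccc(OC(C)=O)cc3)cc(=O)c2c(OC(=O)C(F)(F)F)c1-c1c(OC)cc(OC(=O)C(F)(F)F)c2c(=O)cc(-c3ccc(OC(C)=O)cc3)oc12 | intermediate
13 | DMGF 4',4'''-diacetate, 4',4'''-diacetoxy-5,5''-dihydroxy-7,7''-dimethoxy-6,8''-biflavone (racemic axis) | COc1cc2oc(-c3ccc(OC(C)=O)cc3)cc(=O)c2c(O)c1-c1c(OC)cc(O)c2c(=O)cc(-c3ccc(OC(C)=O)cc3)oc12 | intermediate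
14 | DMGF, 5,5'',4',4'''-tetrahydroxy-7,7''-dimethoxy-6,8''-biflavone (racemic axis) | COc1cc2oc(-c3ccc(O)cc3)cc(=O)c2c(O)c1-c1c(OC)cc(O)c2c(=O)cc(-c3ccc(O)cc3)oc12 | target

Total step count: 10.
Longest linear sequence: 8 steps (4, 5, 6, 7, 9, 10, 11, 13, 14). The branch 1, 2, 3, 7 is equally long.

Steps most likely to fail

Risk 1, step 9.
- **What may go wrong:** Ruthenation of C5-H beside the axis may lag so far behind that of C5''-H that the reaction stalls at the mono-oxygenated stage. The long exposure to the trivalent iodine oxidant would meanwhile wear down the methoxy-bearing rings A and scramble the acetates.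
- **Fallback:** C5 is oxygenated before the axis exists. The fallback sets out from 2 and 6 and comes back at 12.
- **Unit 1:** 2 is condensed with 8 (KOH, EtOH) to (E)-1-(5-bromo-2-hydroxy-4-methoxyphenyl)-3-(4-hydroxyphenyl)prop-2-en-1-one F1. This is closed with I2 in DMSO to 6-bromo-4'-hydroxy-7-methoxyflavone F2 and acetylated to 4'-acetoxy-6-bromo-7-methoxyflavone F3. The conditions of step 9 are applied to this monomer, in which only a bromine atom flanks C5-H. They should give, through 4'-acetoxy-6-bromo-7-methoxy-5-(trifluoroacetoxy)flavone F4, the phenol 4'-acetoxy-6-bromo-5-hydroxy-7-methoxyflavone F5.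
- **Unit 2:** In parallel 6 and 8 give (E)-1-(2-hydroxy-3-iodo-4-methoxyphenyl)-3-(4-hydroxyphenyl)prop-2-en-1-one F6. I2 in DMSO gives 4'-hydroxy-8-iodo-7-methoxyflavone F7. Miyaura borylation (PdCl2(dppf), B2pin2, KOAc, dioxane) gives 4'-hydroxy-7-methoxy-8-(4,4,5,5-tetramethyl-1,3,2-dioxaborolan-2-yl)flavone F8.
- **Union and return:** Suzuki-Miyaura coupling of F5 with F8 (Pd2(dba)3, SPhos, K3PO4, toluene/H2O, 100 °C) now has to build the axis with four ortho substituents. With loss of the acetate in the basic medium it should give 5,4',4'''-trihydroxy-7,7''-dimethoxy-6,8''-biflavone F9. Ac2O (2 equiv) in pyridine at 0 °C acylates only the ring B phenols, since the chelated 5-OH is inert, and gives 4',4'''-diacetoxy-5-hydroxy-7,7''-dimethoxy-6,8''-biflavone F10. In TFA/TFAA this is capped as 4',4'''-diacetoxy-7,7''-dimethoxy-5-(trifluoroacetoxy)-6,8''-biflavone F11. A single ruthenium-catalysed oxygenation at the unhindered C5''-H then leads to 12.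

Risk 2, step 5.
- **What may go wrong:** Protodeboronation of 3 and reductive loss of iodine from the phenoxide of 6 may outrun the slow transmetalation at the doubly flanked carbon.
- **Fallback:** The halves are joined as flavones, so that no phenoxide stands next to halogen or boron. The fallback sets out from 2 and 6 and comes back at 10.
- **Sequence:** 2 is taken through (E)-1-(5-bromo-2-hydroxy-4-methoxyphenyl)-3-(4-hydroxyphenyl)prop-2-en-1-one F1 to 6-bromo-4'-hydroxy-7-methoxyflavone F2 as above. Miyaura borylation then gives 4'-hydroxy-7-methoxy-6-(4,4,5,5-tetramethyl-1,3,2-dioxaborolan-2-yl)flavone F12. 6 is taken through (E)-1-(2-hydroxy-3-iodo-4-methoxyphenyl)-3-(4-hydroxyphenyl)prop-2-en-1-one F6 to 4'-hydroxy-8-iodo-7-methoxyflavone F7. Coupling of F12 with F7 (Pd(OAc)2, SPhos, K3PO4, dioxane/H2O, 90 °C) keeps the less hindered half as the boronate and should give 10 directly, replacing steps 5 to 7.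

Risk 3, step 6.
- **What may go wrong:** The phenoxide form of 8 is a poor electrophile, so the second condensation may stay incomplete. Mono-condensed material and prematurely ring-closed products would then accumulate.
- **Fallback:** Ring C is built by acyl transfer instead of aldol chemistry. The fallback sets out from 7 and comes back at 10.
- **Sequence:** 7 is O-acylated twice with 4-(benzyloxy)benzoyl chloride (pyridine, DMAP) to 3,5'-diacetyl-2',6-dimethoxy-1,1'-biphenyl-2,4'-diyl bis[4-(benzyloxy)benzoate] F13. KOH in pyridine at 50 °C triggers a twofold Baker-Venkataraman acyl shift to 1,1'-(2,4'-dihydroxy-2',6-dimethoxy[1,1'-biphenyl]-3,5'-diyl)bis{3-[4-(benzyloxy)phenyl]propane-1,3-dione} F14. p-TsOH in toluene at 90 °C closes both pyranones by cyclodehydration to 4',4'''-bis(benzyloxy)-7,7''-dimethoxy-6,8''-biflavone F15. Hydrogenolysis (H2, Pd/C, EtOAc/THF, rt) then gives 10.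

Further compounds
F1 | step 9 | (E)-1-(5-bromo-2-hydroxy-4-methoxyphenyl)-3-(4-hydroxyphenyl)prop-2-en-1-one | O=C(/C=C/c1ccc(O)cc1)c1cc(Br)c(OC)cc1O
F2 | step 9 | 6-bromo-4'-hydroxy-7-methoxyflavone | COc1cc2oc(-c3ccc(O)cc3)cc(=O)c2cc1Br
F3 | step 9 | 4'-acetoxy-6-bromo-7-methoxyflavone | COc1cc2oc(-c3ccc(OC(C)=O)cc3)cc(=O)c2cc1Br
F4 | step 9 | 4'-acetoxy-6-bromo-7-methoxy-5-(trifluoroacetoxy)flavone | COc1cc2oc(-c3ccc(OC(C)=O)cc3)cc(=O)c2c(OC(=O)C(F)(F)F)c1Br
F5 | step 9 | 4'-acetoxy-6-bromo-5-hydroxy-7-methoxyflavone | COc1cc2oc(-c3ccc(OC(C)=O)cc3)cc(=O)c2c(O)c1Br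
F6 | step 9 | (E)-1-(2-hydroxy-3-iodo-4-methoxyphenyl)-3-(4-hydroxyphenyl)prop-2-en-1-one | O=C(/C=C/c1ccc(O)cc1)c1ccc(OC)c(I)c1O
F7 | step 9 | 4'-hydroxy-8-iodo-7-methoxyflavone | COc1ccc2c(=O)cc(-c3ccc(O)cc3)oc2c1I
F8 | step 9 | 4'-hydroxy-7-methoxy-8-(4,4,5,5-tetramethyl-1,3,2-dioxaborolan-2-yl)flavone | COc1ccc2c(=O)cc(-c3ccc(O)cc3)oc2c1B1OC(C)(C)C(C)(C)O1
F9 | step 9 | 5,4',4'''-trihydroxy-7,7''-dimethoxy-6,8''-biflavone | COc1cc2oc(-c3ccc(O)cc3)cc(=O)c2c(O)c1-c1c(OC)ccc2c(=O)cc(-c3ccc(O)cc3)oc12
F10 | step 9 | 4',4'''-diacetoxy-5-hydroxy-7,7''-dimethoxy-6,8''-biflavone | COc1cc2oc(-c3ccc(OC(C)=O)cc3)cc(=O)c2c(O)c1-c1c(OC)ccc2c(=O)cc(-c3ccc(OC(C)=O)cc3)oc12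
F11 | step 9 | 4',4'''-diacetoxy-7,7''-dimethoxy-5-(trifluoroacetoxy)-6,8''-biflavone | COc1cc2oc(-c3ccc(OC(C)=O)cc3)cc(=O)c2c(OC(=O)C(F)(F)F)c1-c1c(OC)ccc2c(=O)cc(-c3ccc(OC(C)=O)cc3)oc12
F12 | step 5 | 4'-hydroxy-7-methoxy-6-(4,4,5,5-tetramethyl-1,3,2-dioxaborolan-2-yl)flavone | COc1cc2oc(-c3ccc(O)cc3)cc(=O)c2cc1B1OC(C)(C)C(C)(C)O1
F13 | step 6 | 3,5'-diacetyl-2',6-dimethoxy-1,1'-biphenyl-2,4'-diyl bis[4-(benzyloxy)benzoate] | CC(=O)c1cc(-c2c(OC)ccc(C(C)=O)c2OC(=O)c2ccc(OCc3ccccc3)cc2)c(OC)cc1OC(=O)c1ccc(OCc2ccccc2)cc1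
F14 | step 6 | 1,1'-(2,4'-dihydroxy-2',6-dimethoxy[1,1'-biphenyl]-3,5'-diyl)bis{3-[4-(benzyloxy)phenyl]propane-1,3-dione} | O=C(CC(=O)c1ccc(OCc2ccccc2)cc1)c1cc(-c2c(OC)ccc(C(=O)CC(=O)c3ccc(OCc4ccccc4)cc3)c2O)c(OC)cc1O
F15 | step 6 | 4',4'''-bis(benzyloxy)-7,7''-dimethoxy-6,8''-biflavone | COc1cc2oc(-c3ccc(OCc4ccccc4)cc3)cc(=O)c2cc1-c1c(OC)ccc2c(=O)cc(-c3ccc(OCc4ccccc4)cc3)oc12
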